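## Retrosynthetic overview

1. 25 ⇐ 24 ⇐ 23 ⇐ 22 (ester hydrolysis, O-sulfation, PMB removal) ⇐ aldehyde 20 + phosphonate 21 (vinylogous Horner–Wadsworth–Emmons) ⇐ cis-octalone 16, whose C8 ketone becomes the C8 methyl by methylenation and face-selective hydrogenation.
2. 16 ⇐ acyclic (R)-α'-alkoxy trienone 15 by one chelation-controlled intramolecular Diels–Alder reaction forming the C4a–C8a and C1–C2 bonds. The cyclohexane ring C4a–C5–C6–C7–C8–C8a closes through C4a–C8a in the same event as the cyclohexene ring; no ring exists before this step and none is formed after it.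
3. Enabling feature: the cyclohexene ring C1–C2–C3=C4–C4a–C8a is a Diels–Alder retron whose ene carbon C8a and diene terminus C4a are bridged by the four carbons C5–C8 of the cyclohexane ring. C8 lies next to the ene carbon, so it can be carried as a ketone conjugated to the dienophile, and the C7 oxygen then sits α to that ketone. A chelating metal turns this one stereocentre into control of the diastereoface, and the endo preference of the tether carbonyl gives the cis ring fusion.
4. 15 ⇐ α-alkoxy aldehyde 10 + alkenylzinc from alkyne 11; 10 ⇐ B-alkyl Suzuki–Miyaura coupling of the 9-BBN adduct of (R)-butenediol acetal 6 with iodotriene 4 (from tiglaldehyde 1 by Wittig and Takai olefinations).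

Key step: step 9

Remark on locants: C1–C8a denote the octahydronaphthalene atoms of 25 (C1 dienoic acid chain, C2 butenyl, C3 and C8 methyl, C7 oxygen) and are used in the Why lines for the corresponding atoms of every intermediate; systematic names use their own numbering.

Assumption: 25 is taken as the free hydrogen sulfate/carboxylic acid as drawn; it would be kept as its disodium salt and protonated only at the end.

## Route

Step 1
Reactants: 1 (2E)-2-methylbut-2-enal; 2 2-(triphenyl-λ5-phosphanylidene)propanal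
Product: 3 (2E,4E)-2,4-dimethylhexa-2,4-dienal
Conditions: toluene, 110 °C
Reagents that add atoms: none
Why: Wittig olefination with a stabilised formyl ylide should give the E-trisubstituted enal (aldehyde trans to the butenyl residue), and the more hindered dienal product should react on only slowly.

Step 2
Reactants: 3 (2E,4E)-2,4-dimethylhexa-2,4-dienal
Product: 4 (1E,3E,5E)-1-iodo-3,5-dimethylhepta-1,3,5-triene
Conditions: CHI3, CrCl2, THF/1,4-dioxane, 0 °C → rt, dark
Reagents that add atoms: iodoform IC(I)I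
Why: Takai iodo-olefination: the geminal dichromium species from CHI3 and CrCl2 adds to the aldehyde and anti-eliminates to the E-vinyl iodide, leaving the two existing E double bonds untouched.

Step 3
Reactants: 5 (2R)-but-3-ene-1,2-diol
Product: 6 (4R)-4-ethenyl-2-(4-methoxyphenyl)-1,3-dioxolane (both C2 epimers)
Conditions: 4-methoxybenzaldehyde dimethyl acetal, PPTS (cat.), CH2Cl2, rt
Reagents that add atoms: 4-methoxybenzaldehyde dimethyl acetal COc1ccc(cc1)C(OC)OC
Why: Acid-catalysed transacetalisation closes the five-membered p-methoxybenzylidene acetal without touching the C–O bond at the stereocentre, and the new acetal centre is removed again in step 5.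

Step 4
Reactants: 6 (4R)-4-ethenyl-2-(4-methoxyphenyl)-1,3-dioxolane; 4 (1E,3E,5E)-1-iodo-3,5-dimethylhepta-1,3,5-triene
Product: 8 (4R)-4-[(3E,5E,7E)-5,7-dimethylnona-3,5,7-trien-1-yl]-2-(4-methoxyphenyl)-1,3-dioxolane, via alkylborane 7 (not isolated)
Conditions: 9-BBN, THF, 0 °C → rt; then 4, Pd(dppf)Cl2 (5 mol %), AsPh3, aq. K3PO4, DMF, rt, dark
Reagents that add atoms: none
Why: 9-BBN hydroborates the vinyl group at the terminal carbon, and the B-alkyl Suzuki–Miyaura coupling joins it to the vinyl iodide with retention of the E geometry and without touching the stereocentre.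

Step 5
Reactants: 8 (4R)-4-[(3E,5E,7E)-5,7-dimethylnona-3,5,7-trien-1-yl]-2-(4-methoxyphenyl)-1,3-dioxolane
Product: 9 (2R,5E,7E,9E)-2-[(4-methoxyphenyl)methoxy]-7,9-dimethylundeca-5,7,9-trien-1-ol
Conditions: i-Bu2AlH (3 equiv), CH2Cl2, −78 → 0 °C; aq. sodium potassium tartrate
Reagents that add atoms: none
Why: Regioselective reductive opening of the arylidene acetal: aluminium binds the less hindered primary oxygen, that C–O bond ionises and hydride reduces the oxocarbenium ion, which leaves the PMB ether on the secondary oxygen and the stereocentre unchanged.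

Step 6
Reactants: 9 (2R,5E,7E,9E)-2-[(4-methoxyphenyl)methoxy]-7,9-dimethylundeca-5,7,9-trien-1-ol
Product: 10 (2R,5E,7E,9E)-2-[(4-methoxyphenyl)methoxy]-7,9-dimethylundeca-5,7,9-trienal
Conditions: DMP (1,1,1-triacetoxy-1,1-dihydro-1,2-benziodoxol-3(1H)-one), NaHCO3, CH2Cl2, 0 °C → rt
Reagents that add atoms: none
Why: Dess–Martin oxidation under buffered, base-free conditions should give the α-alkoxy aldehyde without epimerisation and without touching the triene.

Step 7
Reactants: 10 (2R,5E,7E,9E)-2-[(4-methoxyphenyl)methoxy]-7,9-dimethylundeca-5,7,9-trienal; 11 tert-butyl(dimethyl)(prop-2-yn-1-yloxy)silane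
Product: 14 (2E,5R,8E,10E,12E)-1-{[tert-butyl(dimethyl)silyl]oxy}-5-[(4-methoxyphenyl)methoxy]-10,12-dimethyltetradeca-2,8,10,12-tetraen-4-ol (both C4 epimers), via alkenylzirconocene chloride 12 (not isolated), via alkenylmethylzinc 13 (not isolated)
Conditions: 11, Cp2Zr(H)Cl, CH2Cl2, rt; Me2Zn, −65 °C; then 10, −65 → 0 °C
Reagents that add atoms: none
Why: Syn hydrozirconation gives the E-alkenyl metal, zirconium-to-zinc transmetalation gives an alkenylzinc that adds 1,2 to the aldehyde without enolising it, and the new carbinol centre is erased in step 8.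

Step 8
Reactants: 14 (2E,5R,8E,10E,12E)-1-{[tert-butyl(dimethyl)silyl]oxy}-5-[(4-methoxyphenyl)methoxy]-10,12-dimethyltetradeca-2,8,10,12-tetraen-4-ol
Product: 15 (2E,5R,8E,10E,12E)-1-{[tert-butyl(dimethyl)silyl]oxy}-5-[(4-methoxyphenyl)methoxy]-10,12-dimethyltetradeca-2,8,10,12-tetraen-4-one
Conditions: DMP, NaHCO3, CH2Cl2, 0 °C; cold work-up, used at once
Reagents that add atoms: none
Why: Dess–Martin oxidation of the allylic alcohol gives the E-enone and removes the carbinol stereocentre; the β-substituted enone should be isolable if kept cold and dilute.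

Step 9
Reactants: 15 (2E,5R,8E,10E,12E)-1-{[tert-butyl(dimethyl)silyl]oxy}-5-[(4-methoxyphenyl)methoxy]-10,12-dimethyltetradeca-2,8,10,12-tetraen-4-one
Product: 16 (2R,4aR,7S,8R,8aR)-7-[(2E)-but-2-en-2-yl]-8-({[tert-butyl(dimethyl)silyl]oxy}methyl)-2-[(4-methoxyphenyl)methoxy]-6-methyl-3,4,4a,7,8,8a-hexahydronaphthalen-1(2H)-one
Conditions: MgBr2·OEt2 (2.5 equiv), CH2Cl2 (0.005 M), −40 °C → rt
Reagents that add atoms: none
Why: The magnesium-chelated s-cis enone (carbonyl oxygen and C7 ether oxygen on one MgBr2) is the activated dienophile of a concerted, asynchronous intramolecular [4+2] cycloaddition with the E,E-diene; the closest known reaction types are the Lewis-acid-promoted intramolecular Diels–Alder reaction of 1,7,9-decatrien-3-ones to cis-fused 1-octalones and the chelation-controlled Diels–Alder reaction of α'-alkoxy enones. The cyclohexene ring closes as the [4+2] ring through the C4a–C8a and C1–C2 bonds, and the cyclohexane ring closes in the same event as the six-membered tether ring (tether atoms C5–C8) through the C4a–C8a bond, in a chair in which the chelated OPMB group is equatorial and eclipses the carbonyl. C1 and C8a follow from the E-enone by suprafacial addition (H1 and H8a trans), C2 and C4a from the E,E-diene (H2 and H4a cis), and the cis C4a/C8a fusion from the endo orientation of the tether carbonyl, which places the CH2OTBS group exo. The absolute sense comes from C7 alone: with the C7–O bond held in the enone plane by the chelate, the C6–C5 tether can reach only one face of the dienophile, which gives the 1,3-cis relation between the C7 oxygen and the C8a–C1 bond. The step needs endo over exo selectivity and chelate over open-chain face selection; these should be secured by the conjugated tether ketone, the chelating PMB ether at C7 and the non-chelating silyl ether at the far end of the dienophile. Regiochemistry is fixed by the tether length, since only this pairing gives a six-membered tether ring.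

Step 10
Reactants: 16 (2R,4aR,7S,8R,8aR)-7-[(2E)-but-2-en-2-yl]-8-({[tert-butyl(dimethyl)silyl]oxy}methyl)-2-[(4-methoxyphenyl)methoxy]-6-methyl-3,4,4a,7,8,8a-hexahydronaphthalen-1(2H)-one
Product: 17 tert-butyl{[(1S,2S,4aR,7R,8aR)-2-[(2E)-but-2-en-2-yl]-7-[(4-methoxyphenyl)methoxy]-3-methyl-8-methylidene-1,2,4a,5,6,7,8,8a-octahydronaphthalen-1-yl]methoxy}dimethylsilane
Conditions: Zn, CH2Br2, TiCl4 (pre-formed reagent), THF/CH2Cl2, 0 °C → rt
Reagents that add atoms: dibromomethane BrCBr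
Why: Takai–Lombardo methylenation with the non-basic geminal zinc/titanium methylene reagent should convert the hindered, enolisable ketone into the exocyclic alkene without epimerising the adjacent C7 and C8a centres.

Step 11
Reactants: 17 tert-butyl{[(1S,2S,4aR,7R,8aR)-2-[(2E)-but-2-en-2-yl]-7-[(4-methoxyphenyl)methoxy]-3-methyl-8-methylidene-1,2,4a,5,6,7,8,8a-octahydronaphthalen-1-yl]methoxy}dimethylsilane
Product: 18 tert-butyl{[(1S,2S,4aS,7R,8S,8aR)-2-[(2E)-but-2-en-2-yl]-7-[(4-methoxyphenyl)methoxy]-3,8-dimethyl-1,2,4a,5,6,7,8,8a-octahydronaphthalen-1-yl]methoxy}dimethylsilane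
Conditions: H2 (1 atm), RhCl(PPh3)3 (10 mol %), benzene/EtOH, rt
Reagents that add atoms: none
Why: Homogeneous hydrogenation with RhCl(PPh3)3 reduces 1,1-disubstituted alkenes much faster than trisubstituted ones; in the conformer with all cyclohexene-ring substituents equatorial, the lower face of the methylidene group is screened by the axial C7–OPMB group and the axial C8a–C1 bond with its CH2OTBS arm, so hydrogen should add from the upper face and set C8 with the methyl cis to the C7 oxygen (8S).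

Step 12
Reactants: 18 tert-butyl{[(1S,2S,4aS,7R,8S,8aR)-2-[(2E)-but-2-en-2-yl]-7-[(4-methoxyphenyl)methoxy]-3,8-dimethyl-1,2,4a,5,6,7,8,8a-octahydronaphthalen-1-yl]methoxy}dimethylsilane
Product: 19 [(1S,2S,4aS,7R,8S,8aR)-2-[(2E)-but-2-en-2-yl]-7-[(4-methoxyphenyl)methoxy]-3,8-dimethyl-1,2,4a,5,6,7,8,8a-octahydronaphthalen-1-yl]methanol
Conditions: Bu4NF, THF, 0 °C → rt
Reagents that add atoms: none
Why: Fluoride-induced desilylation frees the primary alcohol while the PMB ether and the alkenes are inert.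

Step 13
Reactants: 19 [(1S,2S,4aS,7R,8S,8aR)-2-[(2E)-but-2-en-2-yl]-7-[(4-methoxyphenyl)methoxy]-3,8-dimethyl-1,2,4a,5,6,7,8,8a-octahydronaphthalen-1-yl]methanol
Product: 20 (1S,2S,4aS,7R,8S,8aS)-2-[(2E)-but-2-en-2-yl]-7-[(4-methoxyphenyl)methoxy]-3,8-dimethyl-1,2,4a,5,6,7,8,8a-octahydronaphthalene-1-carbaldehyde
Conditions: DMP, NaHCO3, CH2Cl2, 0 °C
Reagents that add atoms: none
Why: Dess–Martin oxidation under buffered conditions gives the aldehyde without base, so the C1 centre next to the new carbonyl should keep its configuration.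

Step 14
Reactants: 20 (1S,2S,4aS,7R,8S,8aS)-2-[(2E)-but-2-en-2-yl]-7-[(4-methoxyphenyl)methoxy]-3,8-dimethyl-1,2,4a,5,6,7,8,8a-octahydronaphthalene-1-carbaldehyde; 21 ethyl (2E)-4-(diethoxyphosphoryl)but-2-enoate
Product: 22 ethyl (2E,4E)-5-[(1S,2S,4aS,7R,8S,8aR)-2-[(2E)-but-2-en-2-yl]-7-[(4-methoxyphenyl)methoxy]-3,8-dimethyl-1,2,4a,5,6,7,8,8a-octahydronaphthalen-1-yl]penta-2,4-dienoate
Conditions: 21, LiN(SiMe3)2, THF, −78 °C; then 20, −78 → 0 °C
Reagents that add atoms: none
Why: Vinylogous Horner–Wadsworth–Emmons olefination: the phosphonate-stabilised allylic anion adds through the carbon bearing phosphorus and syn-eliminates phosphate to give the new E double bond, the second E double bond is carried by the reagent, and the low temperature should prevent epimerisation at C1.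

Step 15
Reactants: 22 ethyl (2E,4E)-5-[(1S,2S,4aS,7R,8S,8aR)-2-[(2E)-but-2-en-2-yl]-7-[(4-methoxyphenyl)methoxy]-3,8-dimethyl-1,2,4a,5,6,7,8,8a-octahydronaphthalen-1-yl]penta-2,4-dienoate
Product: 23 ethyl (2E,4E)-5-[(1S,2S,4aS,7R,8S,8aR)-2-[(2E)-but-2-en-2-yl]-7-hydroxy-3,8-dimethyl-1,2,4a,5,6,7,8,8a-octahydronaphthalen-1-yl]penta-2,4-dienoate
Conditions: DDQ, CH2Cl2/pH 7 buffer (10:1), 0 °C
Reagents that add atoms: none
Why: Oxidative PMB cleavage: DDQ abstracts hydride from the electron-rich benzylic position and water hydrolyses the oxocarbenium ion, which frees the C7 alcohol with retention while the electron-poor dienoate and the isolated alkenes are left alone.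

Step 16
Reactants: 23 ethyl (2E,4E)-5-[(1S,2S,4aS,7R,8S,8aR)-2-[(2E)-but-2-en-2-yl]-7-hydroxy-3,8-dimethyl-1,2,4a,5,6,7,8,8a-octahydronaphthalen-1-yl]penta-2,4-dienoate
Product: 24 ethyl (2E,4E)-5-[(1S,2S,4aS,7R,8S,8aR)-2-[(2E)-but-2-en-2-yl]-3,8-dimethyl-7-(sulfooxy)-1,2,4a,5,6,7,8,8a-octahydronaphthalen-1-yl]penta-2,4-dienoate
Conditions: SO3·pyridine (5 equiv), pyridine, 40 °C
Reagents that add atoms: sulfur trioxide–pyridine complex O=S(=O)([O-])[n+]1ccccc1
Why: O-Sulfation with the SO3·pyridine complex forms the O–S bond at oxygen, so the C7 configuration is retained, and excess reagent with gentle warming should compensate for the hindered axial alcohol.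

Step 17
Reactants: 24 ethyl (2E,4E)-5-[(1S,2S,4aS,7R,8S,8aR)-2-[(2E)-but-2-en-2-yl]-3,8-dimethyl-7-(sulfooxy)-1,2,4a,5,6,7,8,8a-octahydronaphthalen-1-yl]penta-2,4-dienoate
Product: 25 (2E,4E)-5-[(1S,2S,4aS,7R,8S,8aR)-2-[(2E)-but-2-en-2-yl]-3,8-dimethyl-7-(sulfooxy)-1,2,4a,5,6,7,8,8a-octahydronaphthalen-1-yl]penta-2,4-dienoic acid
Conditions: LiOH, THF/MeOH/H2O, rt; then cold 1 M HCl to pH 2
Reagents that add atoms: lithium hydroxide [Li+].[OH-]
Why: Saponification of the ethyl ester by acyl–oxygen cleavage; alkyl sulfate monoanions resist hydroxide, and brief cold acidification should give the free diacid.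

## Compound list

1 | (2E)-2-methylbut-2-enal (tiglaldehyde) | C/C=C(\C)C=O | starting material
2 | 2-(triphenyl-λ5-phosphanylidene)propanal | CC(C=O)=P(c1ccccc1)(c1ccccc1)c1ccccc1 | starting material
3 | (2E,4E)-2,4-dimethylhexa-2,4-dienal | C/C=C(\C)/C=C(\C)C=O | intermediate
4 | (1E,3E,5E)-1-iodo-3,5-dimethylhepta-1,3,5-triene | C/C=C(\C)/C=C(\C)/C=C/I | intermediate
5 | (2R)-but-3-ene-1,2-diol | C=C[C@@H](O)CO | starting material
6 | (4R)-4-ethenyl-2-(4-methoxyphenyl)-1,3-dioxolane (both C2 epimers) | C=C[C@@H]1COC(c2ccc(OC)cc2)O1 | intermediate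
7 | 9-{2-[(4R)-2-(4-methoxyphenyl)-1,3-dioxolan-4-yl]ethyl}-9-borabicyclo[3.3.1]nonane | C(C[C@@H]1COC(c2ccc(OC)cc2)O1)B1C2CCCC1CCC2 | intermediate
8 | (4R)-4-[(3E,5E,7E)-5,7-dimethylnona-3,5,7-trien-1-yl]-2-(4-methoxyphenyl)-1,3-dioxolane | C/C=C(\C)/C=C(\C)/C=C/CC[C@@H]1COC(c2ccc(OC)cc2)O1 | intermediate
9 | (2R,5E,7E,9E)-2-[(4-methoxyphenyl)methoxy]-7,9-dimethylundeca-5,7,9-trien-1-ol | C/C=C(\C)/C=C(\C)/C=C/CC[C@@H](OCc1ccc(OC)cc1)CO | intermediate
10 | (2R,5E,7E,9E)-2-[(4-methoxyphenyl)methoxy]-7,9-dimethylundeca-5,7,9-trienal | C/C=C(\C)/C=C(\C)/C=C/CC[C@@H](OCc1ccc(OC)cc1)C=O | intermediate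
11 | tert-butyl(dimethyl)(prop-2-yn-1-yloxy)silane | C#CCO[Si](C)(C)C(C)(C)C | starting material
12 | chlorobis(cyclopentadienyl)[(1E)-3-{[tert-butyl(dimethyl)silyl]oxy}prop-1-en-1-yl]zirconium | Cl[Zr](/C=C/CO[Si](C)(C)C(C)(C)C)(C1C=CC=C1)C1C=CC=C1 | intermediate
13 | [(1E)-3-{[tert-butyl(dimethyl)silyl]oxy}prop-1-en-1-yl](methyl)zinc | C[Zn]/C=C/CO[Si](C)(C)C(C)(C)C | intermediate
14 | (2E,5R,8E,10E,12E)-1-{[tert-butyl(dimethyl)silyl]oxy}-5-[(4-methoxyphenyl)methoxy]-10,12-dimethyltetradeca-2,8,10,12-tetraen-4-ol (both C4 epimers) | C/C=C(\C)/C=C(\C)/C=C/CC[C@@H](OCc1ccc(OC)cc1)C(O)/C=C/CO[Si](C)(C)C(C)(C)C | intermediate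
15 | (2E,5R,8E,10E,12E)-1-{[tert-butyl(dimethyl)silyl]oxy}-5-[(4-methoxyphenyl)methoxy]-10,12-dimethyltetradeca-2,8,10,12-tetraen-4-one | C/C=C(\C)/C=C(\C)/C=C/CC[C@@H](OCc1ccc(OC)cc1)C(=O)/C=C/CO[Si](C)(C)C(C)(C)C | intermediate
16 | (2R,4aR,7S,8R,8aR)-7-[(2E)-but-2-en-2-yl]-8-({[tert-butyl(dimethyl)silyl]oxy}methyl)-2-[(4-methoxyphenyl)methoxy]-6-methyl-3,4,4a,7,8,8a-hexahydronaphthalen-1(2H)-one | C/C=C(\C)[C@H]1C(C)=C[C@H]2CC[C@@H](OCc3ccc(OC)cc3)C(=O)[C@H]2[C@@H]1CO[Si](C)(C)C(C)(C)C | intermediate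
17 | tert-butyl{[(1S,2S,4aR,7R,8aR)-2-[(2E)-but-2-en-2-yl]-7-[(4-methoxyphenyl)methoxy]-3-methyl-8-methylidene-1,2,4a,5,6,7,8,8a-octahydronaphthalen-1-yl]methoxy}dimethylsilane | C/C=C(\C)[C@H]1C(C)=C[C@H]2CC[C@@H](OCc3ccc(OC)cc3)C(=C)[C@H]2[C@@H]1CO[Si](C)(C)C(C)(C)C | intermediate
18 | tert-butyl{[(1S,2S,4aS,7R,8S,8aR)-2-[(2E)-but-2-en-2-yl]-7-[(4-methoxyphenyl)methoxy]-3,8-dimethyl-1,2,4a,5,6,7,8,8a-octahydronaphthalen-1-yl]methoxy}dimethylsilane | C/C=C(\C)[C@H]1C(C)=C[C@H]2CC[C@@H](OCc3ccc(OC)cc3)[C@@H](C)[C@H]2[C@@H]1CO[Si](C)(C)C(C)(C)C | intermediate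
19 | [(1S,2S,4aS,7R,8S,8aR)-2-[(2E)-but-2-en-2-yl]-7-[(4-methoxyphenyl)methoxy]-3,8-dimethyl-1,2,4a,5,6,7,8,8a-octahydronaphthalen-1-yl]methanol | C/C=C(\C)[C@H]1C(C)=C[C@H]2CC[C@@H](OCc3ccc(OC)cc3)[C@@H](C)[C@H]2[C@@H]1CO | intermediate
20 | (1S,2S,4aS,7R,8S,8aS)-2-[(2E)-but-2-en-2-yl]-7-[(4-methoxyphenyl)methoxy]-3,8-dimethyl-1,2,4a,5,6,7,8,8a-octahydronaphthalene-1-carbaldehyde | C/C=C(\C)[C@H]1C(C)=C[C@H]2CC[C@@H](OCc3ccc(OC)cc3)[C@@H](C)[C@H]2[C@@H]1C=O | intermediate
21 | ethyl (2E)-4-(diethoxyphosphoryl)but-2-enoate (triethyl 4-phosphonocrotonate) | CCOC(=O)/C=C/CP(=O)(OCC)OCC | starting material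
22 | ethyl (2E,4E)-5-[(1S,2S,4aS,7R,8S,8aR)-2-[(2E)-but-2-en-2-yl]-7-[(4-methoxyphenyl)methoxy]-3,8-dimethyl-1,2,4a,5,6,7,8,8a-octahydronaphthalen-1-yl]penta-2,4-dienoate | C/C=C(\C)[C@H]1C(C)=C[C@H]2CC[C@@H](OCc3ccc(OC)cc3)[C@@H](C)[C@H]2[C@@H]1/C=C/C=C/C(=O)OCC | intermediate
23 | ethyl (2E,4E)-5-[(1S,2S,4aS,7R,8S,8aR)-2-[(2E)-but-2-en-2-yl]-7-hydroxy-3,8-dimethyl-1,2,4a,5,6,7,8,8a-octahydronaphthalen-1-yl]penta-2,4-dienoate | C/C=C(\C)[C@H]1C(C)=C[C@H]2CC[C@@H](O)[C@@H](C)[C@H]2[C@@H]1/C=C/C=C/C(=O)OCC | intermediate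
24 | ethyl (2E,4E)-5-[(1S,2S,4aS,7R,8S,8aR)-2-[(2E)-but-2-en-2-yl]-3,8-dimethyl-7-(sulfooxy)-1,2,4a,5,6,7,8,8a-octahydronaphthalen-1-yl]penta-2,4-dienoate | C/C=C(\C)[C@H]1C(C)=C[C@H]2CC[C@@H](OS(=O)(=O)O)[C@@H](C)[C@H]2[C@@H]1/C=C/C=C/C(=O)OCC | intermediate
25 | (2E,4E)-5-[(1S,2S,4aS,7R,8S,8aR)-2-[(2E)-but-2-en-2-yl]-3,8-dimethyl-7-(sulfooxy)-1,2,4a,5,6,7,8,8a-octahydronaphthalen-1-yl]penta-2,4-dienoic acid | C/C=C(\C)[C@H]1C(C)=C[C@H]2CC[C@@H](OS(=O)(=O)O)[C@@H](C)[C@H]2[C@@H]1/C=C/C=C/C(=O)O | target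

## Step count and risks

Total step count: 17. Longest linear sequence: 16 steps (steps 1, 2 and 4–17, from 1); the branch from 5 (steps 3–17) is 15 steps.

Steps most likely to fail:

Step 9. What may go wrong is erosion of the endo (cis-fusing) selectivity, face selection through a non-chelated conformer, or Lewis-acid-induced decomposition of the electron-rich triene. The fallback replaces metal chelation by an internal hydrogen bond and uses no Lewis acid. It sets out from 15: the PMB ether is cleaved with DDQ in wet CH2Cl2 to give hydroxy enone F1, in which the O–H···O=C hydrogen bond holds the C7–O bond in the enone plane as the chelate would. Heating F1 in dilute toluene at 60–80 °C should give hydroxy octalone F2. Treatment of F2 with 4-methoxybenzyl 2,2,2-trichloroacetimidate and catalytic La(OTf)3 restores the PMB ether, and the route is rejoined at 16.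

Step 11. What may go wrong is loss of face selectivity in hydrogen delivery, migration of the exocyclic double bond into the ring, or a reduction slow enough for the trisubstituted alkenes to compete. The fallback brings in the methyl group as a nucleophile and the hydrogen as a radical. It sets out from 16: MeLi with CeCl3 in THF at −78 °C adds to the ketone to give tertiary alcohol F3 (either C8 epimer serves). Methyl chlorooxoacetate with pyridine and DMAP converts it into methyl oxalate F4. Bu3SnH with AIBN in refluxing toluene should fragment F4 to the planar tertiary C8 radical, which takes hydrogen from the open upper face. This bypasses 17 and rejoins the route at 18.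

Step 10. What may go wrong is enolisation with epimerisation at C8a or C7, or no reaction at the hindered carbonyl. The fallback is a two-stage Peterson olefination. It sets out from 16: Me3SiCH2Li with CeCl3 in THF at −78 °C adds as a non-basic organocerium reagent to give β-hydroxysilane F5, and KH in THF effects the syn-elimination, which rejoins the route at 17.

Further compounds

F1 | step 9 | (2E,5R,8E,10E,12E)-1-{[tert-butyl(dimethyl)silyl]oxy}-5-hydroxy-10,12-dimethyltetradeca-2,8,10,12-tetraen-4-one | C/C=C(\C)/C=C(\C)/C=C/CC[C@@H](O)C(=O)/C=C/CO[Si](C)(C)C(C)(C)C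
F2 | step 9 | (2R,4aR,7S,8R,8aR)-7-[(2E)-but-2-en-2-yl]-8-({[tert-butyl(dimethyl)silyl]oxy}methyl)-2-hydroxy-6-methyl-3,4,4a,7,8,8a-hexahydronaphthalen-1(2H)-one | C/C=C(\C)[C@H]1C(C)=C[C@H]2CC[C@@H](O)C(=O)[C@H]2[C@@H]1CO[Si](C)(C)C(C)(C)C
F3 | step 11 | (2R,4aR,7S,8R,8aR)-7-[(2E)-but-2-en-2-yl]-8-({[tert-butyl(dimethyl)silyl]oxy}methyl)-2-[(4-methoxyphenyl)methoxy]-1,6-dimethyl-1,2,3,4,4a,7,8,8a-octahydronaphthalen-1-ol (C1 epimers) | C/C=C(\C)[C@H]1C(C)=C[C@H]2CC[C@@H](OCc3ccc(OC)cc3)C(C)(O)[C@H]2[C@@H]1CO[Si](C)(C)C(C)(C)C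
F4 | step 11 | (2R,4aR,7S,8R,8aR)-7-[(2E)-but-2-en-2-yl]-8-({[tert-butyl(dimethyl)silyl]oxy}methyl)-2-[(4-methoxyphenyl)methoxy]-1,6-dimethyl-1,2,3,4,4a,7,8,8a-octahydronaphthalen-1-yl methyl oxalate (C1 epimers) | C/C=C(\C)[C@H]1C(C)=C[C@H]2CC[C@@H](OCc3ccc(OC)cc3)C(C)(OC(=O)C(=O)OC)[C@H]2[C@@H]1CO[Si](C)(C)C(C)(C)C
F5 | step 10 | (2R,4aR,7S,8R,8aR)-7-[(2E)-but-2-en-2-yl]-8-({[tert-butyl(dimethyl)silyl]oxy}methyl)-2-[(4-methoxyphenyl)methoxy]-6-methyl-1-[(trimethylsilyl)methyl]-1,2,3,4,4a,7,8,8a-octahydronaphthalen-1-ol (C1 epimers) | C/C=C(\C)[C@H]1C(C)=C[C@H]2CC[C@@H](OCc3ccc(OC)cc3)C(O)(C[Si](C)(C)C)[C@H]2[C@@H]1CO[Si](C)(C)C(C)(C)C
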